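Compound numbers used throughout: **1** 2,4,6‑trihydroxyacetophenone, **4** acetylfilicinic acid, **7** the methylene‑bridged dimer of **1**, **9** the Mannich base of **4**, **11** the tetra‑acetyl tetramer, **13** its hexa‑MOM ether, **14** its deca‑MOM ether, **17** the deca‑MOM ether of the target, **18** the target.

## The problem

Compound **18** is a linear tetramer in which two 2‑butanoyl‑4,4‑dimethylcyclohexane‑1,3,5‑trione rings (rings A, drawn as dienols) flank two butanoylphloroglucinol rings (rings B), joined by three CH2 bridges in the order A–CH2–B–CH2–B–CH2–A and symmetric about the central bridge. There is no stereocenter, so nothing has to be controlled in three dimensions. The difficulty is constitutional: every ring carbon is substituted, and the three bridges must be placed without the shorter and longer oligomers that formaldehyde chemistry gives easily. The ten hydroxyls are acidic enols and phenols, four of them (one beside each acyl group) held in a strong hydrogen bond to the acyl carbonyl. Bridges between such rings break and recombine by retro‑Michael scission in alkali and in strong acid, so the free polyphenol must not sit long under either. Rings A are dearomatised at a gem‑dimethyl carbon, which means two methyl groups have to go onto one ring carbon. The enabling feature is that all four acyl groups are the same C(=O)–CH2–CH2–CH3 chain, on C2 of each ring A and on C3 of each ring B. Each is an acetyl group lengthened by ethyl through the bond between chain carbons 2 and 3, so the framework can be built in the acetyl series and all four chains finished in one operation once the hydroxyls are masked.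

## Retrosynthesis

**18 ⇒ 17.** The ten O–CH2OMe bonds are cut. Methoxymethyl ethers are chosen over methyl ethers, which would need BBr3 on a molecule with three labile bridges, and over benzyl ethers, whose introduction risks C‑benzylation of rings A. The forward step asks only for dilute protic acid in methanol.

**17 ⇒ 14 + iodoethane 15 (key cut).** The bond between chain carbons 2 and 3 is cut in all four butanoyl groups. The neighbouring cut, ring–C(=O), is a Friedel–Crafts acylation; it cannot be run on rings that are already fully substituted and would simply move the chain back to the monomer. The cut between carbonyl carbon and chain carbon 2 would need four hindered carboxyl derivatives. The chosen cut leaves every carbonyl where it is and asks only for a primary SN2 reaction of a methyl ketone enolate. The precursor **14** is eight carbons simpler and belongs to the cheapest acylphloroglucinol series. The forward reaction must form four enolates in one molecule, ethylate each once, and leave the bridges alone.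

**14 ⇒ 13 + chloromethyl methyl ether 12.** The four O–C bonds on the oxygens beside the acetyl groups are cut. These hydroxyls are the chelated ones, and only a strong base opens their hydrogen bond. The precursor **13** already carries six MOM groups, so the strong base meets a molecule with four acidic sites and not a decaol. That keeps the number of ring oxides, and with it the risk of bridge scission, low.

**13 ⇒ 11 + 12.** The six O–C bonds on the oxygens that are not locked to an acetyl carbonyl are cut. The forward step needs only an amine base, and it stops by itself at one free hydroxyl per acetyl group, as is usual for acylphloroglucinols. Capping all ten oxygens in a single strongly basic operation was the neighbouring choice; it would expose the free tetramer **11** as a polyoxide and is harder to drive to completion.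

**11 ⇒ 7 + two 9 (through 10).** The two outer bridges are cut at the ring B carbon. The alternative of cutting the central bridge last, dimerising two A–CH2–B halves with formaldehyde, would expose the labile A–CH2–B links to alkaline formaldehyde. The chosen cut gives a symmetric dimer **7** with exactly one free carbon per ring and an electrophile **10** with exactly one reactive carbon, so oligomers cannot grow. The forward reaction is a double Michael addition of the arene to the enone released from **9**.

**9 ⇒ 4 + N,N‑dimethylmethyleneiminium iodide 8.** The C6–CH2 bond of ring A is cut (Mannich reaction). This stores the one‑carbon electrophile on ring A in a stable form and avoids free formaldehyde, which would convert **4** into its own methylene‑bridged dimer.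

**4 ⇒ 1 + two iodomethane 2.** Both C–CH3 bonds at one ring carbon are cut. The precursor is the commercial aromatic ketone **1**; the forward step is a dearomatising double C‑methylation.

**7 ⇒ two 1 + formaldehyde 5.** The central bridge is cut. Both halves are the same commercial ketone, and the only demand is to stop at the dimer.

## Roads not taken

Alternative 1: Each ring B is cut across two ring bonds, back to the CH2‑linked bis‑diene A2 and two molecules of the ynone A3. In the forward step each diene half adds to A3, with the ketene acetal carbon bonding to the acyl‑bearing alkyne carbon and the CH2‑bearing terminus to the ethoxy‑bearing carbon. Loss of methanol then aromatises both rings and gives the diaryl­methane A1. Merits: the butanoyl chain arrives intact, the substitution pattern is fixed by the polarity of the two components, and the central bridge is carried in A2. Weak points: A1 is only the B–CH2–B core, so ring A and both outer bridges still have to be made as in steps 1, 3 and 4. A2 is a hydrolytically fragile fourfold silyl enol ether that itself takes several steps. The donor‑substituted ynone A3 is a sluggish dienophile. Two aryl ethyl ethers must be cleaved later. Comparison: A1 is the ethylated butanoyl counterpart of **7**, which the chosen plan gets in one step from a commercial ketone, so this road spends its ring‑forming step on an arene that can be bought. It is better in one respect: rings B never face a mono‑alkylation problem. Against that, the chosen plan has the one‑step access to **7** and a key step that also finishes the two ring A chains.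

Alternative 2: Each ring A is cut at three ring bonds, back to the bis‑cyclobutenone A5 and (triisopropylsiloxy)ethyne A6. On heating, each cyclobutenone opens to a vinylketene, adds A6, reopens and closes by electrocyclisation to the six‑membered dienone, giving A4. Merits: the gem‑dimethyl ring is built with a defined oxygen pattern, the poorly selective C‑methylation of step 1 is avoided, and the outer bridges are already in A5, so no Mannich coupling is needed; in ring A regiocontrol this road is better. Weak points: A4 has no acyl group on rings A, so two C‑acylations must follow on a crowded tetramer. Three kinds of protecting group (six benzyl ethers, two ethyl enol ethers, two silyl enol ethers) must be removed. A5 needs a long synthesis, and the thermal cascade has to run twice in one molecule. Comparison: this road is much longer and solves a ring that one step delivers from **1**. The chosen plan accepts a moderate step 1 on a cheap material in return.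

Alternative 3: In each ring B the aryl–C(=O) and the neighbouring aryl–O bonds are cut together, back to the bis(silylaryl triflate) A8 and butanoic acid A9. CsF releases an aryne on each ring, and each inserts into the O–C(acyl) bond of A9 to give the bis(hydroxyaryl ketone) A7. Merits: the full butanoyl group and its ortho hydroxyl enter in one mild step without Friedel–Crafts conditions, and the methoxy group next to the aryne directs the regiochemistry; like the chosen plan, the chain is installed late. Weak points: A8 takes many steps to deliver what an acylphloroglucinol already contains. Two arynes must be generated in one molecule, and O‑arylation to the aryl butanoate competes with insertion. A7 carries four methyl ethers that need BBr3, and rings A with their own butanoyl groups and bridges are not addressed. Comparison: this road installs two of the four chains without any risk of over‑alkylation, which is a real advantage. The chosen plan sets against it one operation for all four chains, acid‑labile protecting groups, and a far shorter route to the framework.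

Key step: step 7

Remarks on the chemistry (assumptions):
- Tautomers: **18** and all enolic intermediates are written in the one tautomeric form used for the target; the keto–enol forms interconvert and are one compound.
- Partly protected tetramer: **13** is written with the free hydroxyl of each ring B between the central bridge and the acetyl group and that of each ring A on the enol carbon beside the acetyl‑bearing carbon; an isomer with the free hydroxyl on the other side of an acetyl group, or material that is already capped further, gives the same **14** in step 6.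
- Enol ethers of rings A: **14** and **17** are written as the cross‑conjugated 2,5‑dienone with both MOM groups on the oxygens next to the gem‑dimethyl carbon; regioisomeric bis‑enol ethers that may accompany them keep the same acetyl groups, react alike in step 7 and give the same **18** in step 8.

## Route

Step 1
Reactants: 1 2,4,6‑trihydroxyacetophenone; 2 iodomethane
Product: 4 acetylfilicinic acid (2‑acetyl‑3,5‑dihydroxy‑4,4‑dimethylcyclohexa‑2,5‑dien‑1‑one), via C‑monomethyl ketone 3 (not isolated)
Conditions: NaOMe (3 equiv), MeI (2.2 equiv), MeOH, 0 °C to rt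
Reagents that add atoms: iodomethane, CI
Why: Base‑mediated dearomatising C‑methylation of the phloroglucinol ring: the first methyl makes the same carbon the most electron‑rich, so the second enters there, and the resulting triketone sits as a stabilised, less nucleophilic enolate; this is the classical entry to acylfilicinic acids, with under‑ and over‑methylated ketones removed by crystallisation.

Step 2
Reactants: 1 2,4,6‑trihydroxyacetophenone (two molecules incorporated, used in excess); 5 formaldehyde
Product: 7 bis(3‑acetyl‑2,4,6‑trihydroxyphenyl)methane, via hydroxymethyl ketone 6 (not isolated)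
Conditions: 37% aq. HCHO (0.4 equiv per ketone), NaOH (0.1 equiv), H2O/MeOH, 0 °C to rt
Reagents that add atoms: formaldehyde, C=O
Why: Phenol–formaldehyde condensation: phenoxide hydroxymethylation to 6, loss of water to an ortho‑quinone methide and Michael addition of a second phenoxide; the ketone is kept in excess and recovered so that the dimer, which still has two free ring carbons, is not bridged further.

Step 3
Reactants: 4 acetylfilicinic acid; 8 N,N‑dimethylmethyleneiminium iodide
Product: 9 2‑acetyl‑6‑[(dimethylamino)methyl]‑3,5‑dihydroxy‑4,4‑dimethylcyclohexa‑2,5‑dien‑1‑one hydroiodide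
Conditions: MeCN, 0 °C to rt
Reagents that add atoms: N,N‑dimethylmethyleneiminium iodide, C=[N+](C)C.[I-]
Why: Mannich reaction of the enolised 1,5‑diketone half of 4 with the preformed iminium ion at C6, the only unsubstituted ring carbon; without added base the product stays an ammonium salt, which cannot lose amine and so does not go on to the methylene‑bridged dimer of 4.

Step 4
Reactants: 7 bis(3‑acetyl‑2,4,6‑trihydroxyphenyl)methane; 9 Mannich base hydroiodide (2.2 equiv)
Product: 11 bis{3‑acetyl‑5‑[(5‑acetyl‑2,4‑dihydroxy‑3,3‑dimethyl‑6‑oxocyclohexa‑1,4‑dien‑1‑yl)methyl]‑2,4,6‑trihydroxyphenyl}methane, via exocyclic methylene trione 10 (not isolated)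
Conditions: NaOAc (2.5 equiv), EtOH, 50 °C
Reagents that add atoms: none
Why: Retro‑Mannich/Michael bridging: acetate frees the zwitterionic Mannich base, which loses dimethylamine (E1cB) to the exocyclic enone 10, and the one free, strongly activated carbon of each ring B of 7 adds to it and rearomatises. The tactic is established for joining cyclic beta‑triketones to acylphloroglucinols through one carbon; here each partner has a single reactive carbon, so no oligomer can grow.

Step 5
Reactants: 11 tetra‑acetyl tetramer; 12 chloromethyl methyl ether
Product: 13 bis{3‑acetyl‑5‑[(5‑acetyl‑4‑hydroxy‑2‑(methoxymethoxy)‑3,3‑dimethyl‑6‑oxocyclohexa‑1,4‑dien‑1‑yl)methyl]‑2‑hydroxy‑4,6‑bis(methoxymethoxy)phenyl}methane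
Conditions: MOMCl (7 equiv), i‑Pr2NEt (9 equiv), CH2Cl2, 0 °C to rt
Reagents that add atoms: chloromethyl methyl ether, COCCl
Why: Amine‑mediated Williamson‑type O‑alkylation with MOMCl caps the vinylogous‑acid enol of each ring A and two of the three phenols of each ring B; the last hydroxyl beside each acetyl group sits in a six‑membered hydrogen bond to the carbonyl, which lowers both its acidity towards the amine and its nucleophilicity, and this is the usual stopping point for acylphloroglucinols under these conditions.

Step 6
Reactants: 13 hexa‑MOM tetra‑acetyl tetramer; 12 chloromethyl methyl ether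
Product: 14 bis{3‑acetyl‑5‑[(5‑acetyl‑2,4‑bis(methoxymethoxy)‑3,3‑dimethyl‑6‑oxocyclohexa‑1,4‑dien‑1‑yl)methyl]‑2,4,6‑tris(methoxymethoxy)phenyl}methane
Conditions: NaH (5 equiv, added in portions to substrate and MOMCl), MOMCl (6 equiv), THF/DMF, 0 °C to rt
Reagents that add atoms: chloromethyl methyl ether, COCCl
Why: Williamson‑type O‑alkylation: NaH opens the four hydrogen bonds irreversibly to give sodium phenoxides and triketone enolates, and MOMCl, a hard oxocarbenium‑like electrophile, goes to oxygen and not to carbon; with six oxygens already capped and each new oxide trapped as it forms, the retro‑Michael pathway has little to work with.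

Step 7
Reactants: 14 deca‑MOM tetra‑acetyl tetramer; 15 iodoethane
Product: 17 bis{3‑butanoyl‑5‑[(5‑butanoyl‑2,4‑bis(methoxymethoxy)‑3,3‑dimethyl‑6‑oxocyclohexa‑1,4‑dien‑1‑yl)methyl]‑2,4,6‑tris(methoxymethoxy)phenyl}methane, via tetralithium tetraenolate 16 (not isolated)
Conditions: LiN(SiMe3)2 (4.4 equiv), THF, −78 °C; then EtI (20 equiv), DMPU, −78 to −30 °C; aq. NH4Cl
Reagents that add atoms: iodoethane, CCI
Why: LiN(SiMe3)2 removes one proton from each acetyl methyl group, the only carbon acids left once all ten hydroxyls are capped, to give the tetraenolate 16, and each enolate carbon then displaces iodide from iodoethane in an SN2 step, forming the bond between chain carbons 2 and 3 of all four butanoyl groups. The closest known reaction type is the alkylation of kinetic lithium enolates of aryl methyl ketones and 2‑acetyl enones with primary alkyl iodides in THF/DMPU. No ring is closed and no stereocenter is formed, because each new bond joins two methylene carbons. The step needs three selectivities: acetyl CH3 against the bridging CH2 groups, carbon against oxygen alkylation, and one ethyl group per site. The first rests on the several pK units between a ketone alpha‑CH and a diarylmethane‑type CH2 and on the absence of any free OH. The second rests on the lithium counter‑ion and the soft iodide electrophile. The third rests on slightly more than one equivalent of base per acetyl group, a large excess of iodoethane with DMPU so that alkylation outruns enolate–ketone proton exchange, and the greater hindrance of the butanoyl alpha‑CH2 between the carbonyl and two flanking ring substituents. Retro‑Michael scission of the bridges is shut off because no ring oxygen can become an oxide.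

Step 8
Reactants: 17 deca‑MOM tetrabutanoyl tetramer
Product: 18 bis{3‑butanoyl‑5‑[(5‑butanoyl‑2,4‑dihydroxy‑3,3‑dimethyl‑6‑oxocyclohexa‑1,4‑dien‑1‑yl)methyl]‑2,4,6‑trihydroxyphenyl}methane (target)
Conditions: 3 M aq. HCl, MeOH, rt to 40 °C
Reagents that add atoms: none
Why: Acid‑catalysed acetal exchange with methanol releases all ten hydroxyls, the vinylogous‑ester enol ethers of rings A cleaving first; since every ring carbon is substituted, the methoxymethyl cation has no free nucleophilic carbon to attack.

## Compound list

No compound of the route has a stereocenter.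

1 | 2,4,6‑trihydroxyacetophenone | CC(=O)c1c(O)cc(O)cc1O | starting material
2 | iodomethane | CI | starting material
3 | 3‑methyl‑2,4,6‑trihydroxyacetophenone (formed in the flask in step 1, not isolated) | CC(=O)c1c(O)cc(O)c(C)c1O | intermediate
4 | acetylfilicinic acid, 2‑acetyl‑3,5‑dihydroxy‑4,4‑dimethylcyclohexa‑2,5‑dien‑1‑one | CC(=O)C1=C(O)C(C)(C)C(O)=CC1=O | intermediate
5 | formaldehyde | C=O | starting material
6 | 3‑(hydroxymethyl)‑2,4,6‑trihydroxyacetophenone (formed in the flask in step 2, not isolated) | CC(=O)c1c(O)cc(O)c(CO)c1O | intermediate
7 | bis(3‑acetyl‑2,4,6‑trihydroxyphenyl)methane | CC(=O)c1c(O)cc(O)c(Cc2c(O)cc(O)c(C(C)=O)c2O)c1O | intermediate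
8 | N,N‑dimethylmethyleneiminium iodide | C=[N+](C)C.[I-] | starting material
9 | 2‑acetyl‑6‑[(dimethylamino)methyl]‑3,5‑dihydroxy‑4,4‑dimethylcyclohexa‑2,5‑dien‑1‑one hydroiodide | CC(=O)C1=C(O)C(C)(C)C(O)=C(C[NH+](C)C)C1=O.[I-] | intermediate
10 | 2‑acetyl‑3‑hydroxy‑4,4‑dimethyl‑6‑methylidenecyclohex‑2‑ene‑1,5‑dione (formed in the flask in step 4, not isolated) | CC(=O)C1=C(O)C(C)(C)C(=O)C(=C)C1=O | intermediate
11 | tetra‑acetyl tetramer, bis{3‑acetyl‑5‑[(5‑acetyl‑2,4‑dihydroxy‑3,3‑dimethyl‑6‑oxocyclohexa‑1,4‑dien‑1‑yl)methyl]‑2,4,6‑trihydroxyphenyl}methane | CC(=O)C1=C(O)C(C)(C)C(O)=C(Cc2c(O)c(Cc3c(O)c(CC4=C(O)C(C)(C)C(O)=C(C(C)=O)C4=O)c(O)c(C(C)=O)c3O)c(O)c(C(C)=O)c2O)C1=O | intermediate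
12 | chloromethyl methyl ether | COCCl | starting material
13 | hexa‑MOM ether of 11 (one hydroxyl beside each of the four acetyl groups left free; the other six as OCH2OCH3) | CC(=O)C1=C(O)C(C)(C)C(OCOC)=C(Cc2c(OCOC)c(Cc3c(OCOC)c(CC4=C(OCOC)C(C)(C)C(O)=C(C(C)=O)C4=O)c(OCOC)c(C(C)=O)c3O)c(O)c(C(C)=O)c2OCOC)C1=O | intermediate
14 | deca‑MOM ether of 11 (all ten hydroxyls as OCH2OCH3) | CC(=O)C1=C(OCOC)C(C)(C)C(OCOC)=C(Cc2c(OCOC)c(Cc3c(OCOC)c(CC4=C(OCOC)C(C)(C)C(OCOC)=C(C(C)=O)C4=O)c(OCOC)c(C(C)=O)c3OCOC)c(OCOC)c(C(C)=O)c2OCOC)C1=O | intermediate
15 | iodoethane | CCI | starting material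
16 | tetralithium tetraenolate of 14, each acetyl group as C(OLi)=CH2 (formed in the flask in step 7, not isolated) | [Li]OC(=C)C1=C(OCOC)C(C)(C)C(OCOC)=C(Cc2c(OCOC)c(Cc3c(OCOC)c(CC4=C(OCOC)C(C)(C)C(OCOC)=C(C(=C)O[Li])C4=O)c(OCOC)c(C(=C)O[Li])c3OCOC)c(OCOC)c(C(=C)O[Li])c2OCOC)C1=O | intermediate
17 | deca‑MOM ether of the target (four butanoyl groups) | CCCC(=O)C1=C(OCOC)C(C)(C)C(OCOC)=C(Cc2c(OCOC)c(Cc3c(OCOC)c(CC4=C(OCOC)C(C)(C)C(OCOC)=C(C(=O)CCC)C4=O)c(OCOC)c(C(=O)CCC)c3OCOC)c(OCOC)c(C(=O)CCC)c2OCOC)C1=O | intermediate
18 | CNP0110234.0, bis{3‑butanoyl‑5‑[(5‑butanoyl‑2,4‑dihydroxy‑3,3‑dimethyl‑6‑oxocyclohexa‑1,4‑dien‑1‑yl)methyl]‑2,4,6‑trihydroxyphenyl}methane | CCCC(=O)C1=C(O)C(C)(C)C(O)=C(Cc2c(O)c(Cc3c(O)c(CC4=C(O)C(C)(C)C(O)=C(C(=O)CCC)C4=O)c(O)c(C(=O)CCC)c3O)c(O)c(C(=O)CCC)c2O)C1=O | target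

## Step count and risk

Total: 8 steps. Longest linear sequence: 7 steps (steps 1, 3, 4, 5, 6, 7, 8); step 2 is the second branch and joins at step 4.

**Step 7 (key step).** The most likely failure is loss of the one‑ethyl‑per‑site control. If proton exchange between unreacted enolates and butanoyl groups already formed competes with the slow SN2 step, the four sites end up as a statistical mix of acetyl, butanoyl and 2‑ethylbutanoyl groups. Two lesser hazards are incomplete enolisation through aggregation of the fourfold lithiated species, and enolate attack on the alkoxy‑enone carbons of rings A of another molecule with loss of a MOM oxide. Fallback from 14, returning at 17: the same enolate 16 is trapped with acetaldehyde at −78 °C. An aldolate is not a carbon nucleophile, so each site can react only once, giving the deca‑MOM tetrakis(3‑hydroxybutanoyl) tetramer F1 as a diastereomer mixture. MsCl/Et3N and then DBU dehydrate it to the deca‑MOM tetrakis[(E)‑but‑2‑enoyl] tetramer F2. H2 over Pd/C in EtOAc saturates the four disubstituted enone double bonds and leaves the tetrasubstituted alkoxy‑enones of rings A, giving 17. The same carbon–carbon bond is made, by addition in place of substitution.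

**Step 6.** The most likely failure is incomplete capping of the four chelated, doubly flanked hydroxyls, or bridge scission and recombination by retro‑Michael reaction of a sodium oxide that waits too long for its electrophile. Step 5 before it is tolerant, since under‑ and over‑capped material converges here. Fallback from 11, returning at 18: permethylation with dimethyl sulfate and K2CO3 in refluxing acetone, a weaker base with a smaller electrophile and the classical exhaustive etherification for this class, gives the deca‑O‑methyl tetra‑acetyl tetramer F3. The conditions of step 7 convert it into the deca‑O‑methyl tetrabutanoyl tetramer F4. BBr3 in CH2Cl2 followed by aqueous work‑up then gives 18. The price is a harsher last step.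

**Step 4.** The most likely failure is self‑consumption of the enone 10 by hetero‑Diels–Alder dimerisation, or its capture by ring A enol set free through reversal of the Mannich reaction, which gives the A–CH2–A dimer. The second addition may also stall at the trimer. Fallback from 7, returning at 11: the polarity is reversed. Twofold aminomethylation of 7 with 8 gives bis[3‑acetyl‑5‑(dimethylaminomethyl)‑2,4,6‑trihydroxyphenyl]methane F5, in which each ring B has used its one free carbon. Heating F5 with an excess of 4 in dioxane releases the ortho‑quinone methide on ring B, and C6 of 4, the only nucleophilic carbon present, adds to it to give 11.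

**Step 8.** The most likely failure is acid‑induced scission or exchange of the bridges if the last, hindered MOM groups come off only under forcing acid, or incomplete deprotection if the acid is kept mild. Fallback from 11, returning at 18: BnBr and K2CO3 in DMF give the deca‑O‑benzyl tetra‑acetyl tetramer F6, with C‑benzylated material removed by chromatography. The conditions of step 7 convert it into the deca‑O‑benzyl tetrabutanoyl tetramer F7. H2 over Pd/C in EtOAc/MeOH removes all ten benzyl groups under neutral conditions and gives 18.

## Further compounds

F1 | step 7 | deca‑MOM tetrakis(3‑hydroxybutanoyl) tetramer, mixture of diastereomers at the four carbinol carbons | CC(O)CC(=O)C1=C(OCOC)C(C)(C)C(OCOC)=C(Cc2c(OCOC)c(Cc3c(OCOC)c(CC4=C(OCOC)C(C)(C)C(OCOC)=C(C(=O)CC(C)O)C4=O)c(OCOC)c(C(=O)CC(C)O)c3OCOC)c(OCOC)c(C(=O)CC(C)O)c2OCOC)C1=O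
F2 | step 7 | deca‑MOM tetrakis[(E)‑but‑2‑enoyl] tetramer | C/C=C/C(=O)C1=C(OCOC)C(C)(C)C(OCOC)=C(Cc2c(OCOC)c(Cc3c(OCOC)c(CC4=C(OCOC)C(C)(C)C(OCOC)=C(C(=O)/C=C/C)C4=O)c(OCOC)c(C(=O)/C=C/C)c3OCOC)c(OCOC)c(C(=O)/C=C/C)c2OCOC)C1=O
F3 | step 6 | deca‑O‑methyl tetra‑acetyl tetramer | CC(=O)C1=C(OC)C(C)(C)C(OC)=C(Cc2c(OC)c(Cc3c(OC)c(CC4=C(OC)C(C)(C)C(OC)=C(C(C)=O)C4=O)c(OC)c(C(C)=O)c3OC)c(OC)c(C(C)=O)c2OC)C1=O
F4 | step 6 | deca‑O‑methyl tetrabutanoyl tetramer | CCCC(=O)C1=C(OC)C(C)(C)C(OC)=C(Cc2c(OC)c(Cc3c(OC)c(CC4=C(OC)C(C)(C)C(OC)=C(C(=O)CCC)C4=O)c(OC)c(C(=O)CCC)c3OC)c(OC)c(C(=O)CCC)c2OC)C1=O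
F5 | step 4 | bis[3‑acetyl‑5‑(dimethylaminomethyl)‑2,4,6‑trihydroxyphenyl]methane | CC(=O)c1c(O)c(CN(C)C)c(O)c(Cc2c(O)c(CN(C)C)c(O)c(C(C)=O)c2O)c1O
F6 | step 8 | deca‑O‑benzyl tetra‑acetyl tetramer | CC(=O)C1=C(OCc5ccccc5)C(C)(C)C(OCc5ccccc5)=C(Cc2c(OCc5ccccc5)c(Cc3c(OCc5ccccc5)c(CC4=C(OCc5ccccc5)C(C)(C)C(OCc5ccccc5)=C(C(C)=O)C4=O)c(OCc5ccccc5)c(C(C)=O)c3OCc5ccccc5)c(OCc5ccccc5)c(C(C)=O)c2OCc5ccccc5)C1=O
F7 | step 8 | deca‑O‑benzyl tetrabutanoyl tetramer | CCCC(=O)C1=C(OCc5ccccc5)C(C)(C)C(OCc5ccccc5)=C(Cc2c(OCc5ccccc5)c(Cc3c(OCc5ccccc5)c(CC4=C(OCc5ccccc5)C(C)(C)C(OCc5ccccc5)=C(C(=O)CCC)C4=O)c(OCc5ccccc5)c(C(=O)CCC)c3OCc5ccccc5)c(OCc5ccccc5)c(C(=O)CCC)c2OCc5ccccc5)C1=O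
A1 | alternative 1 | bis(3‑butanoyl‑2‑ethoxy‑4,6‑dihydroxyphenyl)methane | CCCC(=O)c1c(O)cc(O)c(Cc2c(O)cc(O)c(C(=O)CCC)c2OCC)c1OCC
A2 | alternative 1 | 1,9‑dimethoxy‑1,3,7,9‑tetrakis(trimethylsilyloxy)nona‑1,3,6,8‑tetraene, double‑bond geometry not defined | COC(O[Si](C)(C)C)=CC(O[Si](C)(C)C)=CCC=C(O[Si](C)(C)C)C=C(OC)O[Si](C)(C)C
A3 | alternative 1 | 1‑ethoxyhex‑1‑yn‑3‑one | CCOC#CC(=O)CCC
A4 | alternative 2 | bis{2,4,6‑tris(benzyloxy)‑3‑butanoyl‑5‑[(2‑ethoxy‑3,3‑dimethyl‑4‑oxo‑6‑(triisopropylsilyloxy)cyclohexa‑1,5‑dien‑1‑yl)methyl]phenyl}methane | CCOC1=C(Cc2c(OCc3ccccc3)c(Cc3c(OCc4ccccc4)c(CC4=C(OCC)C(C)(C)C(=O)C=C4O[Si](C(C)C)(C(C)C)C(C)C)c(OCc4ccccc4)c(C(=O)CCC)c3OCc3ccccc3)c(OCc3ccccc3)c(C(=O)CCC)c2OCc2ccccc2)C(O[Si](C(C)C)(C(C)C)C(C)C)=CC(=O)C1(C)C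
A5 | alternative 2 | bis{2,4,6‑tris(benzyloxy)‑3‑butanoyl‑5‑[(2‑ethoxy‑3,3‑dimethyl‑4‑oxocyclobut‑1‑en‑1‑yl)methyl]phenyl}methane | CCOC1=C(Cc2c(OCc3ccccc3)c(Cc3c(OCc4ccccc4)c(CC4=C(OCC)C(C)(C)C4=O)c(OCc4ccccc4)c(C(=O)CCC)c3OCc3ccccc3)c(OCc3ccccc3)c(C(=O)CCC)c2OCc2ccccc2)C(=O)C1(C)C
A6 | alternative 2 | (triisopropylsiloxy)ethyne | C#CO[Si](C(C)C)(C(C)C)C(C)C
A7 | alternative 3 | bis(3‑butanoyl‑4‑hydroxy‑2,6‑dimethoxyphenyl)methane | CCCC(=O)c1c(O)cc(OC)c(Cc2c(OC)cc(O)c(C(=O)CCC)c2OC)c1OC
A8 | alternative 3 | bis[2,6‑dimethoxy‑4‑(trifluoromethylsulfonyloxy)‑3‑(trimethylsilyl)phenyl]methane | C[Si](C)(C)c1c(OS(=O)(=O)C(F)(F)F)cc(OC)c(Cc2c(OC)cc(OS(=O)(=O)C(F)(F)F)c([Si](C)(C)C)c2OC)c1OC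
A9 | alternative 3 | butanoic acid | CCCC(=O)O
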